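**Strategy.** The ten-membered carbocycle (C1–C10, germacrane numbering) is not closed end to end; the bond that matters is C1–C6, which is absent in the target. The C1 ketone and the C6 lactone oxygen lie 1,6 across the ring, and the cis-4,5-epoxide calls for a Z C4=C5 alkene. The ring therefore folds back onto a cyclohexene, the trans-1-isopropenyl-2-alkenyl-4-methylcyclohex-3-ene-1,2-diol 2-methyl ether 18. Its potassium alkoxide undergoes a chair oxy-Cope shift that forms C8–C9, expands the six- to the ten-membered ring and fixes C8. The resulting C1–C10 enolate is hydroxylated in the same flask, which sets C10. The gamma-lactone, epoxide and esters follow.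

Key step: step 13

Assumption: the lipase hydrolyses the (R)-acetate of 2 faster (usual secondary-alcohol preference); if it prefers the (S)-acetate, the recovered (R)-acetate is methanolysed to the same alcohol 3.

Step 1
Reactants: 1 3-methylcyclohex-2-en-1-one
Product: 2 rac-6-acetoxy-3-methylcyclohex-2-en-1-one
Conditions: Mn(OAc)3·2H2O, benzene, reflux (Dean–Stark)
Reagents that add atoms: manganese triacetate, CC(=O)[O-].CC(=O)[O-].CC(=O)[O-].[Mn+3]
Why: Mn(OAc)3 alpha'-acetoxylation: the manganese enolate formed on the saturated side of the enone is oxidised and captured by acetate, so the enone C=C is untouched and the racemic alpha'-acetate results.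

Step 2
Reactants: 2 rac-6-acetoxy-3-methylcyclohex-2-en-1-one
Product: 3 (R)-6-hydroxy-3-methylcyclohex-2-en-1-one
Conditions: lipase PS (Burkholderia cepacia), pH 7 phosphate buffer/MTBE, rt, about half conversion
Reagents that add atoms: none
Why: Lipase-catalysed enantioselective hydrolysis (kinetic resolution) frees only the (R)-alcohol, which fixes the later C1 carbinol configuration; the (S)-acetate stays behind and is removed by chromatography.

Step 3
Reactants: 3 (R)-6-hydroxy-3-methylcyclohex-2-en-1-one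
Product: 4 (R)-3-methyl-6-[(triisopropylsilyl)oxy]cyclohex-2-en-1-one
Conditions: TIPSOTf, 2,6-lutidine, CH2Cl2, 0 °C
Reagents that add atoms: triisopropylsilyl trifluoromethanesulfonate, CC(C)[Si](OS(=O)(=O)C(F)(F)F)(C(C)C)C(C)C
Why: Silylation of the secondary alcohol with a silyl triflate and a hindered pyridine; the bulky TIPS group does not chelate, does not migrate under the later alkoxide conditions and is removed by fluoride alone.

Step 4
Reactants: 5 2-bromoprop-2-en-1-ol
Product: 6 2-bromo-3-(methoxymethoxy)prop-1-ene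
Conditions: MOMCl, i-Pr2NEt, CH2Cl2, 0 °C to rt
Reagents that add atoms: chloromethyl methyl ether, COCCl
Why: O-alkylation of the primary alcohol with an alpha-chloro ether (MOM protection) under amine base leaves the vinyl bromide intact.

Step 5
Reactants: 6 2-bromo-3-(methoxymethoxy)prop-1-ene; 4 (R)-3-methyl-6-[(triisopropylsilyl)oxy]cyclohex-2-en-1-one
Product: 8 (1R,6R)-1-[3-(methoxymethoxy)prop-1-en-2-yl]-3-methyl-6-[(triisopropylsilyl)oxy]cyclohex-2-en-1-ol, via alkenyllithium 7 (not isolated)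
Conditions: 6, t-BuLi (2 equiv), Et2O, −78 °C; then 4, −78 °C; aq. NH4Cl
Reagents that add atoms: none
Why: Bromine–lithium exchange gives a 2-lithioallyl ether whose oxygen sits on an sp3 carbon (no anti-periplanar vinylic alkoxide to eliminate), and its 1,2-addition to the enone carbonyl occurs anti to the pseudoaxial C–OSi bond (polar Felkin–Anh addition), which sets the C6 carbinol centre.

Step 6
Reactants: 8 (1R,6R)-1-[3-(methoxymethoxy)prop-1-en-2-yl]-3-methyl-6-[(triisopropylsilyl)oxy]cyclohex-2-en-1-ol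
Product: 9 {[(1R,2R)-2-methoxy-2-[3-(methoxymethoxy)prop-1-en-2-yl]-4-methylcyclohex-3-en-1-yl]oxy}triisopropylsilane
Conditions: KH, MeI, THF, 0 °C to rt
Reagents that add atoms: iodomethane, CI
Why: Williamson etherification of the tertiary potassium alkoxide with MeI; the methyl ether later distinguishes C6 from C1 and is the chelating group for step 12.

Step 7
Reactants: 10 (4-methoxyphenyl)methanol
Product: 11 1-methoxy-4-{[(methylsulfanyl)methoxy]methyl}benzene
Conditions: NaH, ClCH2SMe, NaI (cat.), DME, 0 °C to rt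
Reagents that add atoms: chloromethyl methyl sulfide, CSCCl
Why: Williamson alkylation of the sodium alkoxide gives the methylthiomethyl ether, the precursor of the alpha-chloro ether.

Step 8
Reactants: 11 1-methoxy-4-{[(methylsulfanyl)methoxy]methyl}benzene
Product: 12 1-[(chloromethoxy)methyl]-4-methoxybenzene
Conditions: SO2Cl2, CH2Cl2, −78 °C; volatiles removed, used at once
Reagents that add atoms: sulfuryl chloride, ClS(Cl)(=O)=O
Why: Chlorinolysis of the O,S-acetal by SO2Cl2 (chlorosulfonium formation and loss of MeSCl) gives the alpha-chloro ether under non-acidic conditions; it is used without purification.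

Step 9
Reactants: 9 {[(1R,2R)-2-methoxy-2-[3-(methoxymethoxy)prop-1-en-2-yl]-4-methylcyclohex-3-en-1-yl]oxy}triisopropylsilane; 12 1-[(chloromethoxy)methyl]-4-methoxybenzene
Product: 14 {[(1R,2R)-2-methoxy-2-{(1E)-1-(methoxymethoxy)-4-[(4-methoxybenzyl)oxy]but-1-en-2-yl}-4-methylcyclohex-3-en-1-yl]oxy}triisopropylsilane, via oxyallyllithium 13 (not isolated)
Conditions: s-BuLi, THF, −78 °C; then 12, −78 to −40 °C; aq. NH4Cl
Reagents that add atoms: none
Why: Metalation of an allyl ether and gamma-alkylation: s-BuLi removes the allylic proton next to the MOM oxygen, O–Li coordination and the bulk of the quaternary substituent hold the oxyallyl anion U-shaped, and SN2 attack of its unhindered terminus on the chloromethyl ether gives the enol ether with oxygen cis to the new CH2CH2O chain (E), so no beta-alkoxyvinyl metal species is ever needed.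

Step 10
Reactants: 14 (TIPS ether)
Product: 15 (1R,2R)-2-methoxy-2-{(1E)-1-(methoxymethoxy)-4-[(4-methoxybenzyl)oxy]but-1-en-2-yl}-4-methylcyclohex-3-en-1-ol
Conditions: TBAF, THF, rt
Reagents that add atoms: none
Why: Fluoride-induced desilylation; the enol acetal, the PMB ether and the tertiary methyl ether are inert to TBAF.

Step 11
Reactants: 15 (secondary alcohol)
Product: 16 (2R)-2-methoxy-2-{(1E)-1-(methoxymethoxy)-4-[(4-methoxybenzyl)oxy]but-1-en-2-yl}-4-methylcyclohex-3-en-1-one
Conditions: Dess–Martin periodinane, NaHCO3, CH2Cl2, 0 °C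
Reagents that add atoms: none
Why: Dess–Martin oxidation of the secondary alcohol under buffered conditions spares the enol ether; the stereocentre that guided step 5 is erased and C6 alone carries the chirality.

Step 12
Reactants: 16 (alpha-methoxy ketone); 17 isopropenylmagnesium bromide
Product: 18 (1R,2R)-2-methoxy-2-{(1E)-1-(methoxymethoxy)-4-[(4-methoxybenzyl)oxy]but-1-en-2-yl}-4-methyl-1-(prop-1-en-2-yl)cyclohex-3-en-1-ol
Conditions: THF, −78 to −40 °C; aq. NH4Cl
Reagents that add atoms: none
Why: Chelation-controlled Grignard addition: magnesium bridges the carbonyl and the alpha-methoxy oxygen, so isopropenyl adds anti to the alkenyl group, which sets C1 and places the two alkenyl groups trans.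

Step 13
Reactants: 18 (trans-dialkenyl cyclohexenediol monomethyl ether)
Product: 21 (4Z,6Z,8S,10R)-10-hydroxy-6-methoxy-8-(methoxymethoxy)-7-{2-[(4-methoxybenzyl)oxy]ethyl}-4,10-dimethylcyclodeca-4,6-dien-1-one (germacrane numbering; C5 and C8 trans across C6=C7), via potassium alkoxide 19 (not isolated), via potassium enolate 20 (not isolated)
Conditions: KH, 18-crown-6, THF, 0 °C to rt; then −78 °C, 2-(phenylsulfonyl)-3-phenyloxaziridine; aq. NH4Cl
Reagents that add atoms: 2-(phenylsulfonyl)-3-phenyloxaziridine, O=S(=O)(N1OC1c1ccccc1)c1ccccc1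
Why: KH/18-crown-6 gives the naked C1 alkoxide 19, whose trans-diequatorial alkenyl groups adopt a chair [3,3] transition state in which C9 bonds to C8 while C1–C6 breaks, giving the C1=C10 enolate and the C6 methyl enol ether (enolate 20). The closest known reaction type is the anionic oxy-Cope ring expansion of 1,2-dialkenylcyclohexanols to cyclodecenones with oxaziridine trapping of the regiodefined enolate. The ten-membered ring is not closed end to end but arises by four-atom ring expansion of the cyclohexene. C8 is set by the E enol ether, which places the C8 oxygen equatorial on the chair; C10 is set by attack of the oxaziridine on the outer face of the tetrasubstituted, ring-trans enolate, whose planar chirality cannot invert because neither O nor CH3 can pass through the ring. The step needs chair over boat, the exocyclic enol ether and not the ring alkene as partner, and oxidation before the enolate equilibrates; these are secured by the trans alkenyl groups (ring bonds C1–C2 and C6–C5 equatorial), by the ring-locked, methyl-bearing C4 terminus, and by adding the oxidant at −78 °C to the aprotic enolate.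

Step 14
Reactants: 21 (alpha-ketol)
Product: 22 (4Z,6Z,8S,10R)-10-acetoxy-6-methoxy-8-(methoxymethoxy)-7-{2-[(4-methoxybenzyl)oxy]ethyl}-4,10-dimethylcyclodeca-4,6-dien-1-one
Conditions: Ac2O, DMAP, Et3N, CH2Cl2, rt to 40 °C
Reagents that add atoms: acetic anhydride, CC(=O)OC(C)=O
Why: DMAP-catalysed acylation of the tertiary alpha-ketol under basic conditions leaves the dienol ether intact; the final C10 acetate is installed now so that no free alpha-hydroxy ketone interferes with the later hydride step.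

Step 15
Reactants: 22 (methyl dienol ether)
Product: 23 (4Z,7S,8S,10R)-10-acetoxy-8-(methoxymethoxy)-7-{2-[(4-methoxybenzyl)oxy]ethyl}-4,10-dimethylcyclodec-4-ene-1,6-dione
Conditions: PPTS (cat.), acetone/H2O, 0 °C
Reagents that add atoms: water, O
Why: Enol ether hydrolysis (C-protonation, hydration, loss of methanol) unmasks the C6 ketone with the Z C4=C5 bond in conjugation; kinetic protonation on the exposed outer face of the configurationally locked ring-trans C6=C7 bond sets 7S.

Step 16
Reactants: 23 (PMB ether)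
Product: 24 (4Z,7S,8S,10R)-10-acetoxy-7-(2-hydroxyethyl)-8-(methoxymethoxy)-4,10-dimethylcyclodec-4-ene-1,6-dione
Conditions: DDQ, CH2Cl2/pH 7 buffer, 0 °C
Reagents that add atoms: none
Why: DDQ oxidation of the PMB ether (benzylic hydride abstraction, hydrolysis of the oxocarbenium) frees the C12 alcohol; the step is postponed until the DDQ-sensitive dienol ether has been hydrolysed.

Step 17
Reactants: 24 (primary alcohol)
Product: 25 (4Z,7S,8S,10R)-10-acetoxy-8-(methoxymethoxy)-4,10-dimethyl-7-(2-oxoethyl)cyclodec-4-ene-1,6-dione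
Conditions: Dess–Martin periodinane, NaHCO3, CH2Cl2, 0 °C
Reagents that add atoms: none
Why: Dess–Martin oxidation of the primary alcohol, the only free hydroxyl, gives the aldehyde without epimerising C7.

Step 18
Reactants: 25 (aldehyde)
Product: 26 (4Z,7S,8S,10R)-10-acetoxy-8-(methoxymethoxy)-4,10-dimethyl-7-(3-oxoprop-1-en-2-yl)cyclodec-4-ene-1,6-dione
Conditions: Eschenmoser's salt, Et3N, CH2Cl2, rt
Reagents that add atoms: N,N-dimethylmethyleneiminium iodide, C=[N+](C)C.[I-]
Why: Aldehyde alpha-methylenation (Mannich reaction with the iminium salt, then E1cB loss of dimethylamine) introduces C13 at the aldehyde stage, because only the aldehyde enolises under Et3N whereas a lactone enolate could not be formed selectively beside the C1 ketone.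

Step 19
Reactants: 26 (enal)
Product: 27 (4Z,7S,8S,10R)-10-acetoxy-8-(methoxymethoxy)-1,6-dioxogermacra-4,11(13)-dien-12-oic acid
Conditions: NaClO2, NaH2PO4, 2-methylbut-2-ene, t-BuOH/H2O, 0 °C to rt
Reagents that add atoms: sodium chlorite, [Na+].[O-]Cl=O
Why: Pinnick oxidation converts the enal into the acrylic acid under buffered conditions that do not touch the ketones, the enone alkene or the MOM ether.

Step 20
Reactants: 27 (gamma-keto acid)
Product: 29 (4Z,6R,7S,8S,10R)-10-acetoxy-8-(methoxymethoxy)-1-oxogermacra-4,11(13)-dien-12,6-olide, via hydroxy acid 28 (not isolated)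
Conditions: NaBH4, CeCl3·7H2O, MeOH, −78 °C; then 1 M HCl to pH 2–3, rt
Reagents that add atoms: none
Why: Luche reduction: the Ce-activated Z-enone carbonyl at C6 is reduced 1,2 in preference to the C1 ketone flanked by the quaternary C10, hydride adds anti to the C7–C8 ring bond and past the C7 hydrogen (Felkin–Anh) so that the new C6 oxygen is cis to C11, and acidification closes the cis-fused gamma-lactone.

Step 21
Reactants: 29 (alpha-methylene lactone)
Product: 31 (4Z,6R,7S,8S,10R,11R)-10-acetoxy-13-hydroxy-8-(methoxymethoxy)-1-oxogermacr-4-en-12,6-olide, via boronate 30 (not isolated)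
Conditions: CuCl (cat.), Xantphos, NaOt-Bu (cat.), B2pin2, MeOH, THF, 0 °C to rt; then NaBO3·4H2O, THF/H2O, rt
Reagents that add atoms: bis(pinacolato)diboron (boryl group of 30), CC1(C)OB(OC1(C)C)B1OC(C)(C)C(C)(C)O1; sodium perborate (oxygen of 31), [Na+].[O-]OB=O
Why: Copper-catalysed conjugate borylation of the alpha-methylene lactone, protonation of the copper enolate by MeOH on the convex face away from C8 (sets 11R, C13 cis to C8), and perborate oxidation of the C–B bond with retention give the hydroxymethyl lactone.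

Step 22
Reactants: 31 (primary alcohol)
Product: 32 (4Z,6R,7S,8S,10R,11R)-10,13-diacetoxy-8-(methoxymethoxy)-1-oxogermacr-4-en-12,6-olide
Conditions: Ac2O, pyridine, DMAP (cat.), CH2Cl2, 0 °C
Reagents that add atoms: acetic anhydride, CC(=O)OC(C)=O
Why: Acetylation of the primary alcohol under mild base at 0 °C avoids E1cB loss of the beta-acyloxy group.

Step 23
Reactants: 32 (MOM ether)
Product: 33 (4Z,6R,7S,8S,10R,11R)-10,13-diacetoxy-8-hydroxy-1-oxogermacr-4-en-12,6-olide
Conditions: Me2BBr, CH2Cl2, −78 °C; then aq. NaHCO3/THF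
Reagents that add atoms: none
Why: Lewis acid cleavage of the MOM acetal by Me2BBr at −78 °C (bromide capture of the oxocarbenium, hydrolysis of the borinate) spares esters, lactone, ketone and alkene; C8–OH is freed only after the alpha-methylene lactone that it could attack is gone.

Step 24
Reactants: 33 (bishomoallylic alcohol)
Product: 34 (4R,5S,6S,7S,8S,10R,11R)-10,13-diacetoxy-4,5-epoxy-8-hydroxy-1-oxogermacran-12,6-olide
Conditions: VO(acac)2 (cat.), t-BuOOH (decane), CH2Cl2, 0 °C to rt
Reagents that add atoms: tert-butyl hydroperoxide, CC(C)(C)OO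
Why: Hydroxyl-directed epoxidation: the vanadium alkoxide of the bishomoallylic C8 hydroxyl, which lies beneath C5 when H6 eclipses the Z alkene (allylic strain), delivers the peroxide oxygen to that face, the one an undirected oxidant does not reach, to give the cis-4,5-epoxide with the 4R,5S configuration.

Step 25
Reactants: 34 (epoxy alcohol)
Product: 35 (4R,5S,6S,7S,8S,10R,11R)-10,13-diacetoxy-4,5-epoxy-8-(methacryloyloxy)-1-oxogermacran-12,6-olide (CNP0166747.1)
Conditions: methacrylic anhydride, DMAP (cat.), i-Pr2NEt, CH2Cl2, 0 °C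
Reagents that add atoms: methacrylic anhydride, CC(=C)C(=O)OC(=O)C(C)=C
Why: DMAP-catalysed esterification of the secondary C8 alcohol with the anhydride under mild amine base tolerates the epoxide and the beta-acetoxy lactone and completes the target.

**Compound list**

1 | 3-methylcyclohex-2-en-1-one | CC1=CC(=O)CCC1 | starting material
2 | rac-6-acetoxy-3-methylcyclohex-2-en-1-one | CC(=O)OC1CCC(C)=CC1=O | intermediate
3 | (R)-6-hydroxy-3-methylcyclohex-2-en-1-one | O[C@@H]1CCC(C)=CC1=O | intermediate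
4 | (R)-3-methyl-6-[(triisopropylsilyl)oxy]cyclohex-2-en-1-one | CC(C)[Si](O[C@@H]1CCC(C)=CC1=O)(C(C)C)C(C)C | intermediate
5 | 2-bromoprop-2-en-1-ol | OCC(Br)=C | starting material
6 | 2-bromo-3-(methoxymethoxy)prop-1-ene | COCOCC(Br)=C | intermediate
7 | [3-(methoxymethoxy)prop-1-en-2-yl]lithium | COCOCC([Li])=C | intermediate
8 | (1R,6R)-1-[3-(methoxymethoxy)prop-1-en-2-yl]-3-methyl-6-[(triisopropylsilyl)oxy]cyclohex-2-en-1-ol | CC(C)[Si](O[C@@H]1CCC(C)=C[C@@]1(O)C(=C)COCOC)(C(C)C)C(C)C | intermediate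
9 | {[(1R,2R)-2-methoxy-2-[3-(methoxymethoxy)prop-1-en-2-yl]-4-methylcyclohex-3-en-1-yl]oxy}triisopropylsilane | CC(C)[Si](O[C@@H]1CCC(C)=C[C@@]1(OC)C(=C)COCOC)(C(C)C)C(C)C | intermediate
10 | (4-methoxyphenyl)methanol | COc1ccc(CO)cc1 | starting material
11 | 1-methoxy-4-{[(methylsulfanyl)methoxy]methyl}benzene | COc1ccc(COCSC)cc1 | intermediate
12 | 1-[(chloromethoxy)methyl]-4-methoxybenzene | COc1ccc(COCCl)cc1 | intermediate
13 | lithium oxyallyl anion of 9 (lithiated at the OMOM-bearing carbon) | [Li+].CC(C)[Si](O[C@@H]1CCC(C)=C[C@@]1(OC)C(=C)[CH-]OCOC)(C(C)C)C(C)C | intermediate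
14 | {[(1R,2R)-2-methoxy-2-{(1E)-1-(methoxymethoxy)-4-[(4-methoxybenzyl)oxy]but-1-en-2-yl}-4-methylcyclohex-3-en-1-yl]oxy}triisopropylsilane | CC(C)[Si](O[C@@H]1CCC(C)=C[C@@]1(OC)/C(CCOCc2ccc(OC)cc2)=C/OCOC)(C(C)C)C(C)C | intermediate
15 | (1R,2R)-2-methoxy-2-{(1E)-1-(methoxymethoxy)-4-[(4-methoxybenzyl)oxy]but-1-en-2-yl}-4-methylcyclohex-3-en-1-ol | O[C@@H]1CCC(C)=C[C@@]1(OC)/C(CCOCc2ccc(OC)cc2)=C/OCOC | intermediate
16 | (2R)-2-methoxy-2-{(1E)-1-(methoxymethoxy)-4-[(4-methoxybenzyl)oxy]but-1-en-2-yl}-4-methylcyclohex-3-en-1-one | O=C1CCC(C)=C[C@@]1(OC)/C(CCOCc2ccc(OC)cc2)=C/OCOC | intermediate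
17 | isopropenylmagnesium bromide | CC(=C)[Mg]Br | starting material
18 | (1R,2R)-2-methoxy-2-{(1E)-1-(methoxymethoxy)-4-[(4-methoxybenzyl)oxy]but-1-en-2-yl}-4-methyl-1-(prop-1-en-2-yl)cyclohex-3-en-1-ol | O[C@@]1(C(C)=C)CCC(C)=C[C@@]1(OC)/C(CCOCc2ccc(OC)cc2)=C/OCOC | intermediate
19 | potassium alkoxide of 18 | [K+].[O-][C@@]1(C(C)=C)CCC(C)=C[C@@]1(OC)/C(CCOCc2ccc(OC)cc2)=C/OCOC | intermediate
20 | potassium C1(10)-enolate of the ring-expanded trienone (C2 and C9 trans across C1=C10; C5 and C8 trans across C6=C7; 8S) | [K+].COCO[C@H]1C/C(C)=C(\[O-])CC/C(C)=C\C(OC)=C1/CCOCc2ccc(OC)cc2 | intermediate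
21 | (4Z,6Z,8S,10R)-10-hydroxy-6-methoxy-8-(methoxymethoxy)-7-{2-[(4-methoxybenzyl)oxy]ethyl}-4,10-dimethylcyclodeca-4,6-dien-1-one | COCO[C@H]1C[C@@](C)(O)C(=O)CC/C(C)=C\C(OC)=C1/CCOCc2ccc(OC)cc2 | intermediate
22 | (4Z,6Z,8S,10R)-10-acetoxy-6-methoxy-8-(methoxymethoxy)-7-{2-[(4-methoxybenzyl)oxy]ethyl}-4,10-dimethylcyclodeca-4,6-dien-1-one | COCO[C@H]1C[C@@](C)(OC(C)=O)C(=O)CC/C(C)=C\C(OC)=C1/CCOCc2ccc(OC)cc2 | intermediate
23 | (4Z,7S,8S,10R)-10-acetoxy-8-(methoxymethoxy)-7-{2-[(4-methoxybenzyl)oxy]ethyl}-4,10-dimethylcyclodec-4-ene-1,6-dione | COCO[C@H]1C[C@@](C)(OC(C)=O)C(=O)CC/C(C)=C\C(=O)[C@H]1CCOCc2ccc(OC)cc2 | intermediate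
24 | (4Z,7S,8S,10R)-10-acetoxy-7-(2-hydroxyethyl)-8-(methoxymethoxy)-4,10-dimethylcyclodec-4-ene-1,6-dione | COCO[C@H]1C[C@@](C)(OC(C)=O)C(=O)CC/C(C)=C\C(=O)[C@H]1CCO | intermediate
25 | (4Z,7S,8S,10R)-10-acetoxy-8-(methoxymethoxy)-4,10-dimethyl-7-(2-oxoethyl)cyclodec-4-ene-1,6-dione | COCO[C@H]1C[C@@](C)(OC(C)=O)C(=O)CC/C(C)=C\C(=O)[C@H]1CC=O | intermediate
26 | (4Z,7S,8S,10R)-10-acetoxy-8-(methoxymethoxy)-4,10-dimethyl-7-(3-oxoprop-1-en-2-yl)cyclodec-4-ene-1,6-dione | COCO[C@H]1C[C@@](C)(OC(C)=O)C(=O)CC/C(C)=C\C(=O)[C@H]1C(=C)C=O | intermediate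
27 | (4Z,7S,8S,10R)-10-acetoxy-8-(methoxymethoxy)-1,6-dioxogermacra-4,11(13)-dien-12-oic acid | COCO[C@H]1C[C@@](C)(OC(C)=O)C(=O)CC/C(C)=C\C(=O)[C@H]1C(=C)C(=O)O | intermediate
28 | (4Z,6R,7R,8S,10R)-10-acetoxy-6-hydroxy-8-(methoxymethoxy)-1-oxogermacra-4,11(13)-dien-12-oic acid | COCO[C@H]1C[C@@](C)(OC(C)=O)C(=O)CC/C(C)=C\[C@@H](O)[C@H]1C(=C)C(=O)O | intermediate
29 | (4Z,6R,7S,8S,10R)-10-acetoxy-8-(methoxymethoxy)-1-oxogermacra-4,11(13)-dien-12,6-olide | COCO[C@H]1C[C@@](C)(OC(C)=O)C(=O)CC/C(C)=C\[C@H]2OC(=O)C(=C)[C@H]21 | intermediate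
30 | (4Z,6R,7S,8S,10R,11S)-10-acetoxy-8-(methoxymethoxy)-1-oxo-13-(4,4,5,5-tetramethyl-1,3,2-dioxaborolan-2-yl)germacr-4-en-12,6-olide | COCO[C@H]1C[C@@](C)(OC(C)=O)C(=O)CC/C(C)=C\[C@H]2OC(=O)[C@@H](CB3OC(C)(C)C(C)(C)O3)[C@H]21 | intermediate
31 | (4Z,6R,7S,8S,10R,11R)-10-acetoxy-13-hydroxy-8-(methoxymethoxy)-1-oxogermacr-4-en-12,6-olide | COCO[C@H]1C[C@@](C)(OC(C)=O)C(=O)CC/C(C)=C\[C@H]2OC(=O)[C@@H](CO)[C@H]21 | intermediate
32 | (4Z,6R,7S,8S,10R,11R)-10,13-diacetoxy-8-(methoxymethoxy)-1-oxogermacr-4-en-12,6-olide | COCO[C@H]1C[C@@](C)(OC(C)=O)C(=O)CC/C(C)=C\[C@H]2OC(=O)[C@@H](COC(C)=O)[C@H]21 | intermediate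
33 | (4Z,6R,7S,8S,10R,11R)-10,13-diacetoxy-8-hydroxy-1-oxogermacr-4-en-12,6-olide | O[C@H]1C[C@@](C)(OC(C)=O)C(=O)CC/C(C)=C\[C@H]2OC(=O)[C@@H](COC(C)=O)[C@H]21 | intermediate
34 | (4R,5S,6S,7S,8S,10R,11R)-10,13-diacetoxy-4,5-epoxy-8-hydroxy-1-oxogermacran-12,6-olide | O[C@H]1C[C@@](C)(OC(C)=O)C(=O)CC[C@@]2(C)O[C@H]2[C@H]2OC(=O)[C@@H](COC(C)=O)[C@H]21 | intermediate
35 | (4R,5S,6S,7S,8S,10R,11R)-10,13-diacetoxy-4,5-epoxy-8-(methacryloyloxy)-1-oxogermacran-12,6-olide (CNP0166747.1) | C=C(C)C(=O)O[C@H]1C[C@@](C)(OC(C)=O)C(=O)CC[C@@]2(C)O[C@H]2[C@H]2OC(=O)[C@@H](COC(C)=O)[C@H]21 | target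

**Step count.** Total: 25 steps. Longest linear sequence: 22 steps (from 1 through steps 1–3, 5, 6 and 9–25).

**Steps most likely to fail**

Step 13. What may go wrong: the alkoxide may fragment heterolytically into an enone and a methoxy-stabilised pentadienyl anion that recombines without chair control. The enolate may also equilibrate to the C1–C2 side before it is oxidised, or the product alkoxide may add to the sulfonimine by-product. Fallback (sets out from 18, returns at 21): the tertiary alcohol would be silylated with N-(trimethylsilyl)imidazole to the trimethylsilyl ether of 18 F1. This would be rearranged without base by a thermal siloxy-Cope shift (toluene, 180–200 °C, base-washed sealed tube) through the same chair to the trimethylsilyl enol ether of the ring-expanded trienone F2. MeLi (THF, 0 °C) would then release the lithium C1(10)-enolate F3 regiospecifically, and 2-(phenylsulfonyl)-3-phenyloxaziridine at −78 °C would give 21.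

Step 9. What may go wrong: deprotonation at a competing allylic site, or alkylation at the oxygen-bearing carbon instead of the terminus of the oxyallyl anion. Fallback (sets out from 4, returns at 14): methyl 4-hydroxybutanoate would be protected with 4-methoxybenzyl 2,2,2-trichloroacetimidate (acid catalysis) to methyl 4-[(4-methoxybenzyl)oxy]butanoate F4. Its lithium enolate F5 (LDA, THF, −78 °C) would add to 4 anti to the silyloxy group to give the beta-hydroxy ester F6. O-Methylation without base (MeOTf, 2,6-di-tert-butyl-4-methylpyridine) would give the methyl ether F7, and DIBAL-H at −78 °C would give the aldehyde F8. The potassium enolate of F8, F9 (KHMDS, THF, −78 °C), would be O-alkylated with MOMCl, the oxygen settling trans to the quaternary carbon for steric reasons, to return 14.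

Step 24. What may go wrong: the C8 hydroxyl may be tied up as a transannular hemiketal with the C1 ketone, so that delivery is slow and undirected oxidation reaches the other face of the alkene. Fallback (sets out from 33, returns at 35): the alcohol would first be acylated with methacrylic anhydride to the 8-O-methacryloyl alkene F10. NBS in DME/H2O would form the bromonium ion on the exposed face and water would open it at the tertiary C4 from the opposite side to give the 5-bromo-4-hydroxy compound F11. Ag2O (THF, rt) would close the ring with inversion at C5, placing the epoxide oxygen on the face opposite to the one a peracid would reach, to give 35.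

**Further compounds**

F1 | step 13 | trimethylsilyl ether of 18 | C[Si](C)(C)O[C@@]1(C(C)=C)CCC(C)=C[C@@]1(OC)/C(CCOCc2ccc(OC)cc2)=C/OCOC
F2 | step 13 | trimethylsilyl enol ether of the ring-expanded trienone (1-silyloxy-cyclodeca-1(10),4,6-triene, 8S) | COCO[C@H]1C/C(C)=C(\O[Si](C)(C)C)CC/C(C)=C\C(OC)=C1/CCOCc2ccc(OC)cc2
F3 | step 13 | lithium C1(10)-enolate of the ring-expanded trienone | [Li+].COCO[C@H]1C/C(C)=C(\[O-])CC/C(C)=C\C(OC)=C1/CCOCc2ccc(OC)cc2
F4 | step 9 | methyl 4-[(4-methoxybenzyl)oxy]butanoate | COC(=O)CCCOCc1ccc(OC)cc1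
F5 | step 9 | lithium enolate of F4 | [Li+].COC([O-])=CCCOCc1ccc(OC)cc1
F6 | step 9 | methyl 2-{(1R,6R)-1-hydroxy-3-methyl-6-[(triisopropylsilyl)oxy]cyclohex-2-en-1-yl}-4-[(4-methoxybenzyl)oxy]butanoate (mixture at C2 of the ester) | CC(C)[Si](O[C@@H]1CCC(C)=C[C@@]1(O)C(CCOCc2ccc(OC)cc2)C(=O)OC)(C(C)C)C(C)C
F7 | step 9 | methyl ether of F6 | CC(C)[Si](O[C@@H]1CCC(C)=C[C@@]1(OC)C(CCOCc2ccc(OC)cc2)C(=O)OC)(C(C)C)C(C)C
F8 | step 9 | 2-{(1R,6R)-1-methoxy-3-methyl-6-[(triisopropylsilyl)oxy]cyclohex-2-en-1-yl}-4-[(4-methoxybenzyl)oxy]butanal | CC(C)[Si](O[C@@H]1CCC(C)=C[C@@]1(OC)C(CCOCc2ccc(OC)cc2)C=O)(C(C)C)C(C)C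
F9 | step 9 | potassium enolate of F8 | [K+].CC(C)[Si](O[C@@H]1CCC(C)=C[C@@]1(OC)C(CCOCc2ccc(OC)cc2)=C[O-])(C(C)C)C(C)C
F10 | step 24 | (4Z,6R,7S,8S,10R,11R)-10,13-diacetoxy-8-(methacryloyloxy)-1-oxogermacr-4-en-12,6-olide | C=C(C)C(=O)O[C@H]1C[C@@](C)(OC(C)=O)C(=O)CC/C(C)=C\[C@H]2OC(=O)[C@@H](COC(C)=O)[C@H]21
F11 | step 24 | 5-bromo-4-hydroxy compound (bromohydrin of F10; C4–OH anti to C5–Br) | C=C(C)C(=O)O[C@H]1C[C@@](C)(OC(C)=O)C(=O)CC[C@@](C)(O)[C@H](Br)[C@H]2OC(=O)[C@@H](COC(C)=O)[C@H]21
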